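**Strategy**

Ring E is cut at two adjacent carbons of the central resorcinol ring B: B6, which carries the ring-E CH2 and lies meta to both ring-B oxygens (on B2 and B4), and B1, which carries C3 of dihydrofuran D2. One palladium/norbornene operation joins a ring-B iodide (iodine on B1, MOM ethers on B2 and B4, B6–H free) to an enantioenriched 2,2-diarylethyl bromide whose ring F bears an (E)-4-methoxystyryl arm: ortho alkylation makes B6–CH2, the ipso Heck closure makes B1–C3(D2) and ring E. Position B6, closed to electrophilic substitution, is thus reached from the neighbouring iodide; D2 and D1 are added afterwards.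

Key step: step 7

Labels:
- Ring B carbons: B1 (bears C3 of D2), B2 (O of D2), B3 (H), B4 (O of D1), B5 (C3 of D1), B6 (ring-E CH2).
- Ring E: B6–CH2–CH(ring A)–F1–F6–C3(D2)–B1.
- Ring A: the 2,4-dioxygenated phenyl on the ring-E methine.
- Ring F: F1 (on the methine), F2 and F4 (oxygens), F6 (on C3 of D2).
- D2 is the dihydrofuran on B1/B2; D1 is the dihydrofuran on B5/B4.

Assumption 1: the target's arrangement of D2 relative to the ring-E methine is taken to be the thermodynamically preferred one, so the equilibrating acid closure of step 8 is expected to deliver it.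

Assumption 2: the hand of the chiral catalyst in step 14 is quoted for the required sense and would be confirmed on a model substrate; the antipode is used if the sense is opposite. A model substrate would also serve to select the ligand enantiomer for step 4.

**Route**

Step 1
Reactants: 1 2-bromo-3,5-dimethoxybenzaldehyde; 2 diethyl (4-methoxybenzyl)phosphonate
Product: 3 (E)-2-bromo-1,5-dimethoxy-3-(4-methoxystyryl)benzene
Conditions: KOt-Bu, THF, 0 °C → rt
Reagents that add atoms: none
Why: Horner–Wadsworth–Emmons olefination of an aryl aldehyde with a benzylic phosphonate anion, which should give the (E)-stilbene and leaves the aryl bromide untouched.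

Step 2
Reactants: 3 (E)-2-bromo-1,5-dimethoxy-3-(4-methoxystyryl)benzene; 4 2',4'-dimethoxyacetophenone
Product: 6 rac-1-(2,4-dimethoxyphenyl)-1-{2,4-dimethoxy-6-[(E)-4-methoxystyryl]phenyl}ethanol, via aryllithium 5 (not isolated)
Conditions: n-BuLi, THF, −78 °C; then 4, LaCl3·2LiCl, −78 → 0 °C
Reagents that add atoms: none
Why: Bromine–lithium exchange followed by 1,2-addition of the ortho-methoxy-stabilised aryllithium to the ketone, the lanthanum salt activating the carbonyl so that addition outruns enolisation; the carbinol centre is racemic and is removed in step 3.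

Step 3
Reactants: 6 rac-1-(2,4-dimethoxyphenyl)-1-{2,4-dimethoxy-6-[(E)-4-methoxystyryl]phenyl}ethanol
Product: 7 1-(2,4-dimethoxyphenyl)-1-{2,4-dimethoxy-6-[(E)-4-methoxystyryl]phenyl}ethene
Conditions: TsOH·H2O (5 mol %), toluene, 50 °C
Reagents that add atoms: none
Why: Acid-catalysed E1 dehydration of a tertiary, doubly benzylic alcohol that ionises readily because both aryl groups are electron-rich, with only the methyl group able to lose a proton.

Step 4
Reactants: 7 1-(2,4-dimethoxyphenyl)-1-{2,4-dimethoxy-6-[(E)-4-methoxystyryl]phenyl}ethene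
Product: 9 (R)-2-(2,4-dimethoxyphenyl)-2-{2,4-dimethoxy-6-[(E)-4-methoxystyryl]phenyl}ethanol, via pinacol boronate 8 (not isolated)
Conditions: CuCl (5 mol %), DTBM-SEGPHOS (whichever enantiomer gives (R)-9), KOt-Bu (10 mol %), HBpin (1.2 equiv), THF, rt; then NaOH, H2O2, THF/H2O, 0 °C
Reagents that add atoms: pinacolborane, CC1(C)OBOC1(C)C (boron and pinacol of 8 only); hydrogen peroxide, OO (hydroxyl oxygen of 9)
Why: Copper hydride-catalysed anti-Markovnikov asymmetric hydroboration of a 1,1-disubstituted vinylarene followed by stereoretentive C–B oxidation; the chiral bisphosphine selects the alkene face in the hydrocupration that places hydrogen on the internal carbon (twisted 2,6-disubstituted ring F against near-coplanar ring A), and the open terminal methylene should react before the flanked internal stilbene.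

Step 5
Reactants: 9 (R)-2-(2,4-dimethoxyphenyl)-2-{2,4-dimethoxy-6-[(E)-4-methoxystyryl]phenyl}ethanol
Product: 10 (R)-2-(2,4-dimethoxyphenyl)-2-{2,4-dimethoxy-6-[(E)-4-methoxystyryl]phenyl}ethyl bromide
Conditions: CBr4, PPh3, CH2Cl2, 0 °C
Reagents that add atoms: carbon tetrabromide, BrC(Br)(Br)Br
Why: Appel bromination of a primary alcohol by SN2 displacement of the oxyphosphonium group under cold, neutral conditions that should leave the benzylic stereocentre and the stilbene untouched; the bromide is used promptly.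

Step 6
Reactants: 11 4-iodoresorcinol
Product: 12 1-iodo-2,4-bis(methoxymethoxy)benzene
Conditions: MOMCl, i-Pr2NEt, CH2Cl2, 0 °C → rt
Reagents that add atoms: chloromethyl methyl ether, COCCl
Why: Double O-alkylation of the phenols (acetal protection); using the same acid-labile group on both oxygens needs no differentiation of the two phenols and lets one later acid step unmask both without hydrogenolysis next to benzylic ethers.

Step 7
Reactants: 10 (R)-2-(2,4-dimethoxyphenyl)-2-{2,4-dimethoxy-6-[(E)-4-methoxystyryl]phenyl}ethyl bromide; 12 1-iodo-2,4-bis(methoxymethoxy)benzene (1.5 equiv)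
Product: 13 (5E,11R)-11-(2,4-dimethoxyphenyl)-1,3-dimethoxy-5-(4-methoxybenzylidene)-6,8-bis(methoxymethoxy)-10,11-dihydro-5H-dibenzo[a,d][7]annulene
Conditions: Pd(OAc)2 (10 mol %), tri(2-furyl)phosphine (22 mol %), norbornene (4 equiv), Cs2CO3 (4 equiv), MeCN, 85 °C
Reagents that add atoms: none
Why: Catellani ortho-alkylation/Heck annulation: zerovalent palladium inserts into the B1–I bond of 12, norbornene insertion and B6–H palladation give a five-membered palladacycle, and oxidative addition of the primary bromide 10 to tetravalent palladium with reductive elimination forms B6–CH2. With both ortho positions now occupied norbornene is extruded, and the B1–palladium species carbopalladates the tethered stilbene and undergoes syn β-hydride elimination to the (E)-benzylidene. The closest known reaction is the norbornene-mediated ortho-alkylation/intramolecular Heck synthesis of benzo-fused five- to seven-membered carbocycles from ortho-substituted aryl iodides and bromoalkyl alkenes. Ring E closes in the 7-exo-trig mode at the alkene carbon attached to F6, the 8-endo alternative being disfavoured by the tether. No stereocentre is created and the ring-E methine (R) is not involved, the alkene geometry following from syn insertion and syn elimination of the only β-hydrogen. The step needs alkylation at B6 before any Heck event, which is secured by the single ortho substituent (B2–OMOM) and the norbornene relay, since the aryl palladium iodide is trapped by norbornene faster than by the internal stilbene.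

Step 8
Reactants: 13 (5E,11R)-11-(2,4-dimethoxyphenyl)-1,3-dimethoxy-5-(4-methoxybenzylidene)-6,8-bis(methoxymethoxy)-10,11-dihydro-5H-dibenzo[a,d][7]annulene
Product: 15 D2-closed phenol (D2 2R,3R-trans; ring-E methine R; B4–OH free), via bis-phenol 14 (not isolated)
Conditions: HCl (3 M aq), MeOH/THF, 50 °C; then TsOH·H2O (0.2 equiv), HFIP/CH2Cl2, rt, dilute
Reagents that add atoms: none
Why: Acid-catalysed acetal cleavage followed by Brønsted acid hydroalkoxylation of the ortho-hydroxy triarylethylene: protonation at C3 gives the 4-methoxybenzylic cation, which B2–OH captures, and because ionisation at C2 and proton loss from C3 are reversible the ring should settle as the 2,3-trans isomer with C3 in the more stable orientation relative to the ring-E methine (2R,3R).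

Step 9
Reactants: 15 D2-closed phenol
Product: 16 salicylaldehyde (15 with CHO on B5)
Conditions: MgCl2, Et3N, (CH2O)n, MeCN, 80 °C
Reagents that add atoms: paraformaldehyde (as formaldehyde), C=O
Why: Magnesium phenoxide-directed ortho-formylation, expected at B5 because that ortho position is para to the D2 oxygen whereas B3 lies between two oxygens and is the less nucleophilic site of a resorcinol ether.

Step 10
Reactants: 16 salicylaldehyde; 17 4-methoxybenzyl chloride
Product: 18 B4–O-(4-methoxybenzyl) ether of 16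
Conditions: K2CO3, DMF, 50 °C
Reagents that add atoms: none
Why: Williamson etherification of the phenol; the benzylic CH2 introduced here later becomes C2 of D1.

Step 11
Reactants: 18 B4–O-(4-methoxybenzyl) ether of 16; 19 3,5-dimethoxyphenylmagnesium chloride
Product: 20 diarylmethanol (B5–CH(OH)(3,5-dimethoxyphenyl); both carbinol epimers)
Conditions: THF, 0 °C → rt
Reagents that add atoms: none
Why: Grignard 1,2-addition to the aryl aldehyde; the carbinol epimers are not separated because this centre is oxidised in step 12.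

Step 12
Reactants: 20 diarylmethanol
Product: 21 diaryl ketone (B5–C(=O)(3,5-dimethoxyphenyl))
Conditions: Dess–Martin periodinane, CH2Cl2, rt
Reagents that add atoms: none
Why: Dess–Martin oxidation of a secondary diarylmethanol under near-neutral conditions compatible with the electron-rich arenes and the benzylic ethers.

Step 13
Reactants: 21 diaryl ketone
Product: 22 hydrazone of 21
Conditions: N2H4·H2O (excess), AcOH (cat.), EtOH, 85 °C, sealed tube
Reagents that add atoms: hydrazine hydrate (as hydrazine), NN
Why: Acid-catalysed condensation of the ketone with excess hydrazine to the free hydrazone, heated because the carbonyl is flanked by two ortho substituents.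

Step 14
Reactants: 22 hydrazone of 21
Product: 24 cis-D1 octamethyl ether (D1 2S,3R), via diazo compound 23 (not isolated)
Conditions: MnO2, CH2Cl2, rt, filter; then Rh2(R-PTAD)4 (1 mol %), CH2Cl2, 0 °C → rt
Reagents that add atoms: none
Why: Oxidation of the hydrazone to the diaryldiazomethane and dirhodium-catalysed donor/donor carbene 1,5-insertion into the ether-activated benzylic C–H bond, a known enantioselective route to 2,3-diaryl-2,3-dihydrobenzofurans; the chiral carboxylate ligands choose the carbene face and set C3 of D1 (R), and the concerted insertion places the two aryl groups cis (C2 S).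

Step 15
Reactants: 24 cis-D1 octamethyl ether
Product: 25 octa-O-methyl ether of the target (D1 2R,3R-trans)
Conditions: TFA, CH2Cl2, 0 °C → rt
Reagents that add atoms: none
Why: Acid-mediated epimerisation at C2 of D1 through reversible heterolysis of the O–C2 bond to the 4-methoxybenzylic cation, which should reclose to the more stable trans isomer (C2 R) while C3 cannot ionise and keeps its configuration.

Step 16
Reactants: 25 octa-O-methyl ether of the target
Product: 26 CNP0154047.1
Conditions: BBr3, CH2Cl2, −78 °C → rt; then H2O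
Reagents that add atoms: none
Why: Boron tribromide cleavage of the eight aryl methyl ethers; no stereocentre is formed and both dihydrofurans are already in their stable trans forms.

**Compound list**

1 | 2-bromo-3,5-dimethoxybenzaldehyde | COc1cc(OC)c(Br)c(C=O)c1 | starting material
2 | diethyl (4-methoxybenzyl)phosphonate | CCOP(=O)(OCC)Cc1ccc(OC)cc1 | starting material
3 | (E)-2-bromo-1,5-dimethoxy-3-(4-methoxystyryl)benzene | COc1ccc(/C=C/c2cc(OC)cc(OC)c2Br)cc1 | intermediate
4 | 2',4'-dimethoxyacetophenone | CC(=O)c1ccc(OC)cc1OC | starting material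
5 | 2,4-dimethoxy-6-[(E)-4-methoxystyryl]phenyllithium | [Li]c1c(OC)cc(OC)cc1/C=C/c1ccc(OC)cc1 | intermediate
6 | rac-1-(2,4-dimethoxyphenyl)-1-{2,4-dimethoxy-6-[(E)-4-methoxystyryl]phenyl}ethanol | CC(O)(c1ccc(OC)cc1OC)c1c(OC)cc(OC)cc1/C=C/c1ccc(OC)cc1 | intermediate
7 | 1-(2,4-dimethoxyphenyl)-1-{2,4-dimethoxy-6-[(E)-4-methoxystyryl]phenyl}ethene | C=C(c1ccc(OC)cc1OC)c1c(OC)cc(OC)cc1/C=C/c1ccc(OC)cc1 | intermediate
8 | pinacol (R)-2-(2,4-dimethoxyphenyl)-2-{2,4-dimethoxy-6-[(E)-4-methoxystyryl]phenyl}ethylboronate | CC1(C)OB(C[C@H](c2ccc(OC)cc2OC)c2c(OC)cc(OC)cc2/C=C/c2ccc(OC)cc2)OC1(C)C | intermediate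
9 | (R)-2-(2,4-dimethoxyphenyl)-2-{2,4-dimethoxy-6-[(E)-4-methoxystyryl]phenyl}ethanol | OC[C@H](c1ccc(OC)cc1OC)c1c(OC)cc(OC)cc1/C=C/c1ccc(OC)cc1 | intermediate
10 | (R)-2-(2,4-dimethoxyphenyl)-2-{2,4-dimethoxy-6-[(E)-4-methoxystyryl]phenyl}ethyl bromide | BrC[C@H](c1ccc(OC)cc1OC)c1c(OC)cc(OC)cc1/C=C/c1ccc(OC)cc1 | intermediate
11 | 4-iodoresorcinol | Oc1ccc(I)c(O)c1 | starting material
12 | 1-iodo-2,4-bis(methoxymethoxy)benzene (I on B1; MOM ethers on B2 and B4) | COCOc1ccc(I)c(OCOC)c1 | intermediate
13 | (5E,11R)-11-(2,4-dimethoxyphenyl)-1,3-dimethoxy-5-(4-methoxybenzylidene)-6,8-bis(methoxymethoxy)-10,11-dihydro-5H-dibenzo[a,d][7]annulene | COCOc1cc(OCOC)cc2c1/C(=C/c1ccc(OC)cc1)c1cc(OC)cc(OC)c1[C@@H](c1ccc(OC)cc1OC)C2 | intermediate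
14 | (5E,11R)-11-(2,4-dimethoxyphenyl)-1,3-dimethoxy-5-(4-methoxybenzylidene)-10,11-dihydro-5H-dibenzo[a,d][7]annulene-6,8-diol | Oc1cc(O)cc2c1/C(=C/c1ccc(OC)cc1)c1cc(OC)cc(OC)c1[C@@H](c1ccc(OC)cc1OC)C2 | intermediate
15 | D2-closed phenol: rings B, E, F with D2 = (2R,3R)-trans-2-(4-methoxyphenyl)-2,3-dihydrofuran (O on B2; C3 on B1 and F6); ring-E methine (R) bearing 2,4-dimethoxyphenyl; OMe on F2 and F4; B4–OH; B5–H | Oc1cc2c3c(c1)C[C@H](c1ccc(OC)cc1OC)c1c(OC)cc(OC)cc1[C@H]3[C@H](c1ccc(OC)cc1)O2 | intermediate
16 | salicylaldehyde: 15 with CHO on B5 | Oc1cc2c3c(c1C=O)C[C@H](c1ccc(OC)cc1OC)c1c(OC)cc(OC)cc1[C@H]3[C@H](c1ccc(OC)cc1)O2 | intermediate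
17 | 4-methoxybenzyl chloride | COc1ccc(CCl)cc1 | starting material
18 | B4–O-(4-methoxybenzyl) ether of 16 | COc1ccc(COc2cc3c4c(c2C=O)C[C@H](c2ccc(OC)cc2OC)c2c(OC)cc(OC)cc2[C@H]4[C@H](c2ccc(OC)cc2)O3)cc1 | intermediate
19 | 3,5-dimethoxyphenylmagnesium chloride (THF solution) | COc1cc(OC)cc([Mg]Cl)c1 | starting material
20 | diarylmethanol: 18 with B5–CH(OH)(3,5-dimethoxyphenyl), both carbinol epimers | COc1ccc(COc2cc3c4c(c2C(O)c2cc(OC)cc(OC)c2)C[C@H](c2ccc(OC)cc2OC)c2c(OC)cc(OC)cc2[C@H]4[C@H](c2ccc(OC)cc2)O3)cc1 | intermediate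
21 | diaryl ketone: B5–C(=O)(3,5-dimethoxyphenyl) | COc1ccc(COc2cc3c4c(c2C(=O)c2cc(OC)cc(OC)c2)C[C@H](c2ccc(OC)cc2OC)c2c(OC)cc(OC)cc2[C@H]4[C@H](c2ccc(OC)cc2)O3)cc1 | intermediate
22 | hydrazone of 21 | COc1ccc(COc2cc3c4c(c2C(=NN)c2cc(OC)cc(OC)c2)C[C@H](c2ccc(OC)cc2OC)c2c(OC)cc(OC)cc2[C@H]4[C@H](c2ccc(OC)cc2)O3)cc1 | intermediate
23 | diaryldiazomethane from 22 | COc1ccc(COc2cc3c4c(c2C(=[N+]=[N-])c2cc(OC)cc(OC)c2)C[C@H](c2ccc(OC)cc2OC)c2c(OC)cc(OC)cc2[C@H]4[C@H](c2ccc(OC)cc2)O3)cc1 | intermediate
24 | cis-D1 octamethyl ether: D1 closed (O on B4; C3 on B5), (2S,3R)-cis-2-(4-methoxyphenyl)-3-(3,5-dimethoxyphenyl); other centres as in 15 | COc1ccc([C@H]2Oc3cc4c5c(c3[C@H]2c2cc(OC)cc(OC)c2)C[C@H](c2ccc(OC)cc2OC)c2c(OC)cc(OC)cc2[C@H]5[C@H](c2ccc(OC)cc2)O4)cc1 | intermediate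
25 | octa-O-methyl ether of the target: D1 (2R,3R)-trans; D2 (2R,3R)-trans; ring-E methine R | COc1ccc([C@@H]2Oc3cc4c5c(c3[C@H]2c2cc(OC)cc(OC)c2)C[C@H](c2ccc(OC)cc2OC)c2c(OC)cc(OC)cc2[C@H]5[C@H](c2ccc(OC)cc2)O4)cc1 | intermediate
26 | CNP0154047.1: D1 (2R,3R); D2 (2R,3R); ring-E methine R | Oc1ccc([C@@H]2Oc3cc4c5c(c3[C@H]2c2cc(O)cc(O)c2)C[C@H](c2ccc(O)cc2O)c2c(O)cc(O)cc2[C@H]5[C@H](c2ccc(O)cc2)O4)cc1 | target

**Step count**

Total: 16 steps. Longest linear sequence: 15 steps (steps 1–5, then 7–16).

**Steps most likely to fail**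

1. Step 7. The β-hydrogen of 10 is doubly benzylic, so loss of HBr under the carbonate base, or aryl-assisted ionisation with 1,2-aryl shift, may outrun the slow oxidative addition of this β-branched bromide to the palladacycle. The aryl palladium species formed after alkylation may also be diverted into direct arylation of ring A. Fallback (the two bonds are made in separate operations), setting out from 10 and returning at 13: commercial 5-iodoresorcinol is protected (MOMCl, i-Pr2NEt) as 1-iodo-3,5-bis(methoxymethoxy)benzene F1 and brominated ortho to iodine and para to one acetal oxygen (NBS, MeCN, 0 °C) to give 2-bromo-1-iodo-3,5-bis(methoxymethoxy)benzene F2. Bromide 10 is converted with zinc dust and LiCl (THF, 40 °C) into the (R)-alkylzinc bromide F3, which undergoes Negishi coupling at the C–I bond of F2 (Pd(OAc)2, CPhos, THF, rt) to give the (R)-aryl bromide F4. Intramolecular Heck cyclisation of F4 (Pd(OAc)2, P(t-Bu)3·HBF4, Cs2CO3, DMF, 100 °C) then closes ring E 7-exo and gives 13.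

2. Step 8. If re-ionisation is slow, protonation of the benzylidene may fix the hydrogen at C3 of D2 on the face that is kinetically, not thermodynamically, preferred; prolonged acid may also erode the ring-E methine through reversible Friedel–Crafts ionisation. Fallback (kinetic, reagent-delivered hydrogen instead of equilibrating protonation), setting out from 13 and returning at 15: hydroboration of 13 with BH3·SMe2 (THF, 0 °C → rt) adds H to C3 and boron to the 4-methoxybenzylic carbon in a syn fashion from the more open face, giving the alkylborane F5. Oxidation (NaOH, H2O2) gives the secondary benzylic alcohol F6. Brief treatment with HCl in MeOH then removes both MOM groups, and the B2 phenol displaces the ionised benzylic hydroxyl to give the trans ring of 15 without passing through the alkene.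

3. Step 4. The catalyst may discriminate poorly between two alkene faces flanked by similar ortho-methoxyaryl groups, and hydrocupration of the stilbene may compete. Fallback (resolution instead of asymmetric catalysis), setting out from 7 and returning at 9: hydroboration with 9-BBN (THF, rt), which is selective for the terminal methylene, gives the racemic B-alkyl-9-borabicyclononane F7. Oxidation (NaOH, H2O2) gives the racemic alcohol F8. Preparative chromatography on a chiral stationary phase (supercritical CO2/MeOH) then affords 9, and the (S)-alcohol F9 is set aside.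

**Further compounds**

F1 | step 7 | 1-iodo-3,5-bis(methoxymethoxy)benzene | COCOc1cc(I)cc(OCOC)c1
F2 | step 7 | 2-bromo-1-iodo-3,5-bis(methoxymethoxy)benzene | COCOc1cc(I)c(Br)c(OCOC)c1
F3 | step 7 | (R)-2-(2,4-dimethoxyphenyl)-2-{2,4-dimethoxy-6-[(E)-4-methoxystyryl]phenyl}ethylzinc bromide | Br[Zn]C[C@H](c1ccc(OC)cc1OC)c1c(OC)cc(OC)cc1/C=C/c1ccc(OC)cc1
F4 | step 7 | (R)-2-bromo-1-[2-(2,4-dimethoxyphenyl)-2-{2,4-dimethoxy-6-[(E)-4-methoxystyryl]phenyl}ethyl]-3,5-bis(methoxymethoxy)benzene | COCOc1cc(OCOC)c(Br)c(C[C@H](c2ccc(OC)cc2OC)c2c(OC)cc(OC)cc2/C=C/c2ccc(OC)cc2)c1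
F5 | step 8 | alkylborane: 13 with H on C3 (R) and BH2 on the 4-methoxybenzylic carbon, syn addition | COCOc1cc(OCOC)cc2c1[C@H]([C@@H](B)c1ccc(OC)cc1)c1cc(OC)cc(OC)c1[C@@H](c1ccc(OC)cc1OC)C2
F6 | step 8 | secondary alcohol: 13 with H on C3 (R) and OH on the 4-methoxybenzylic carbon (R) | COCOc1cc(OCOC)cc2c1[C@H]([C@@H](O)c1ccc(OC)cc1)c1cc(OC)cc(OC)c1[C@@H](c1ccc(OC)cc1OC)C2
F7 | step 4 | rac-9-[2-(2,4-dimethoxyphenyl)-2-{2,4-dimethoxy-6-[(E)-4-methoxystyryl]phenyl}ethyl]-9-borabicyclo[3.3.1]nonane | C1CC2CCCC(C1)B2CC(c1ccc(OC)cc1OC)c1c(OC)cc(OC)cc1/C=C/c1ccc(OC)cc1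
F8 | step 4 | rac-2-(2,4-dimethoxyphenyl)-2-{2,4-dimethoxy-6-[(E)-4-methoxystyryl]phenyl}ethanol | OCC(c1ccc(OC)cc1OC)c1c(OC)cc(OC)cc1/C=C/c1ccc(OC)cc1
F9 | step 4 | (S)-2-(2,4-dimethoxyphenyl)-2-{2,4-dimethoxy-6-[(E)-4-methoxystyryl]phenyl}ethanol | OC[C@@H](c1ccc(OC)cc1OC)c1c(OC)cc(OC)cc1/C=C/c1ccc(OC)cc1
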